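Overview (isochromene numbering: C1, O2, C3, C4, C4a, C5 to C8, C8a): the last disconnection is the C8–O acyl bond, which leads back to the 7,8-diol (secondary C8–OH beside tertiary C7–OH) and a silyl-protected orsellinic acid.
Enabling feature: the carbocycle C4a–C5–C6–C7–C8–C8a holds an α-ketol (C6 ketone next to the C7 methyl carbinol). Moving C8 back from C7 to C6 contracts this ring to a 1-acetylcyclopent-2-en-1-ol. The vinylogous ester O2–C3=C4–C4a=C5–C6=O of the pyran is the adduct of the C1 hydroxyl to a C3≡C4 alkyne conjugated with that ketone.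
One Lewis acid operation therefore turns a monocyclic enynyl cyclopentene ketol into the whole bicycle. Ring order: five-membered carbocycle (bought), six-membered carbocycle (ring expansion), pyran (6-endo-dig).
The ketol comes from (R)-4-silyloxycyclopent-2-enone by three carbonyl additions: formaldehyde aldol, pentenynyllithium with oxidative transposition, and a 1-ethoxyvinyl anion. The bought C8 centre sets C8a and C6, and C6 sets C7.

Key step: step 8

Remark: crotonaldehyde, (R)-4-(tert-butyldimethylsilyloxy)cyclopent-2-enone and orsellinic acid are taken as commercial; TBS = tert-butyldimethylsilyl; where the descriptor of an untouched centre switches between R and S along the route, only CIP priorities change.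

Step 1
Reactants: 1 (E)-but-2-enal (crotonaldehyde)
Product: 2 (3E)-1,1-dibromopenta-1,3-diene
Conditions: CBr4, PPh3, CH2Cl2, 0 °C
Reagents that add atoms: carbon tetrabromide, BrC(Br)(Br)Br
Why: Corey–Fuchs dibromoolefination (Wittig-type reaction of Ph3P=CBr2 with the aldehyde) leaves the E-propenyl unit untouched and stores the volatile enyne in a form that is easy to handle.

Step 2
Reactants: 3 (4R)-4-(TBSO)cyclopent-2-en-1-one
Product: 5 (4S,5R)-4-(TBSO)-5-(hydroxymethyl)cyclopent-2-en-1-one (substituents trans), via lithium enolate 4 (not isolated)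
Conditions: LiN(iPr)2, THF, −78 °C; monomeric HCHO (cracked paraformaldehyde), −78 °C; sat. aq. NH4Cl
Reagents that add atoms: formaldehyde, C=O
Why: Kinetic α'-deprotonation gives the cross-conjugated enolate, whose aldol addition to formaldehyde (hydroxymethylation, precedented on 4-oxygenated cyclopentenones) takes place anti to the neighbouring silyloxy group and sets C8a trans to C8, which is also the more stable arrangement at this epimerisable centre.

Step 3
Reactants: 5 (4S,5R)-4-(TBSO)-5-(hydroxymethyl)cyclopent-2-en-1-one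
Product: 6 (4S,5R)-4-(TBSO)-5-(TBSO-methyl)cyclopent-2-en-1-one
Conditions: TBSCl, imidazole, CH2Cl2, 0 °C to rt
Reagents that add atoms: tert-butyldimethylsilyl chloride, CC(C)(C)[Si](C)(C)Cl
Why: Standard imidazole-mediated silylation of the primary alcohol masks the aldol hydroxyl before it can eliminate or undergo retro-aldol cleavage and creates no stereocentre.

Step 4
Reactants: 2 (3E)-1,1-dibromopenta-1,3-diene; 6 (4S,5R)-4-(TBSO)-5-(TBSO-methyl)cyclopent-2-en-1-one
Product: 8 (1S,4S,5R)-4-(TBSO)-5-(TBSO-methyl)-1-[(3E)-pent-3-en-1-yn-1-yl]cyclopent-2-en-1-ol, via lithium pentenynide 7 (not isolated)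
Conditions: 2, n-BuLi (2.05 equiv), THF, −78 to 0 °C; then 6, −78 °C; sat. aq. NH4Cl
Reagents that add atoms: none
Why: The second stage of the Corey–Fuchs sequence (bromine–lithium exchange, Fritsch–Buttenberg–Wiechell shift, deprotonation) gives the acetylide, which adds 1,2 to the enone, expected anti to the adjacent silyloxymethyl group, and the new carbinol centre is erased in step 5 so that either epimer serves.

Step 5
Reactants: 8 (1S,4S,5R)-4-(TBSO)-5-(TBSO-methyl)-1-[(3E)-pent-3-en-1-yn-1-yl]cyclopent-2-en-1-ol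
Product: 9 (4R,5R)-5-(TBSO)-4-(TBSO-methyl)-3-[(3E)-pent-3-en-1-yn-1-yl]cyclopent-2-en-1-one
Conditions: pyridinium chlorochromate [C5H5NH][CrO3Cl], 4 Å MS, CH2Cl2, rt
Reagents that add atoms: pyridinium chlorochromate, [O-][Cr](=O)(=O)Cl.c1cc[nH+]cc1
Why: Babler–Dauben oxidative transposition, in which the chromate ester of the tertiary allylic alcohol undergoes a [3,3] shift and is oxidised at the new position, moves the oxygen next to C8 and leaves the enynyl group on C4a without touching C8 or C8a.

Step 6
Reactants: 9 (4R,5R)-5-(TBSO)-4-(TBSO-methyl)-3-[(3E)-pent-3-en-1-yn-1-yl]cyclopent-2-en-1-one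
Product: 10 (1S,4R,5R)-5-(TBSO)-4-(TBSO-methyl)-1-(1-ethoxyethenyl)-3-[(3E)-pent-3-en-1-yn-1-yl]cyclopent-2-en-1-ol
Conditions: ethyl vinyl ether, t-BuLi, THF, −78 to 0 °C; CeCl3, −78 °C; then 9, −78 °C; sat. aq. NH4Cl
Reagents that add atoms: ethyl vinyl ether, C=COCC
Why: 1,2-Addition of an acyl anion equivalent (1-ethoxyvinyl organocerium, weakly basic towards the enolisable enone) from the face opposite to the adjacent C8 silyloxy group, as in additions to 2-substituted cyclopentanones, sets C6 with its hydroxyl cis to O8.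

Step 7
Reactants: 10 (1S,4R,5R)-5-(TBSO)-4-(TBSO-methyl)-1-(1-ethoxyethenyl)-3-[(3E)-pent-3-en-1-yn-1-yl]cyclopent-2-en-1-ol
Product: 12 1-[(1S,4R,5R)-5-(TBSO)-1-hydroxy-4-(hydroxymethyl)-3-[(3E)-pent-3-en-1-yn-1-yl]cyclopent-2-en-1-yl]ethan-1-one, via bis-silyl ketol 11 (not isolated)
Conditions: AcOH/THF/H2O (3:1:1), rt
Reagents that add atoms: water, O
Why: General acid hydrolysis of the enol ether to the methyl ketone is much faster than ionisation of the tertiary alcohol, and the same medium then cleaves the primary silyl ether while the hindered secondary C8 silyl ether stays (standard primary over secondary desilylation).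

Step 8
Reactants: 12 1-[(1S,4R,5R)-5-(TBSO)-1-hydroxy-4-(hydroxymethyl)-3-[(3E)-pent-3-en-1-yn-1-yl]cyclopent-2-en-1-yl]ethan-1-one
Product: 14 (7R,8R,8aR)-8-(TBSO)-7-hydroxy-7-methyl-3-[(1E)-prop-1-en-1-yl]-1,7,8,8a-tetrahydro-6H-isochromen-6-one, via ring-expanded enynone ketol 13 (not isolated)
Conditions: Sc(OTf)3 (20 mol %), 2,6-di-tert-butylpyridine (10 mol %), 4 Å MS, ClCH2CH2Cl, 60 °C
Reagents that add atoms: none
Why: Proposed new method: Sc(OTf)3 should hold the C6 hydroxyl and the acetyl oxygen of 12 in a five-membered chelate, in which C8 shifts with its bonding pair and with retention from C6 to the activated acetyl carbon C7 (α-ketol or acyloin rearrangement), so that the cyclopentene grows to the cyclohexenone, C6 becomes the ketone and C7 the methyl carbinol of 13. The metal then sits on a C6 carbonyl that is conjugated through C5=C4a with the C4≡C3 bond, the C1 hydroxyl adds to the electrophilic δ-terminus C3 (also stabilised by the propenyl group), and the pyran ring closes in the 6-endo-dig mode, proton transfer to C4 completing the dienol ether of 14. The closest known reaction types are the Lewis acid or aluminium alkoxide ring enlargement of 1-acylcyclopentanols to 2-alkyl-2-hydroxycyclohexanones (steroid D-homoannulation, acyloin shifts catalysed by trivalent scandium or aluminium) and the acid-promoted 6-endo-dig cyclisation of hydroxy ynones to pyranones, but neither the shift on a 1-acetylcyclopent-2-en-1-ol nor the coupling of the two events has been shown. C7, the only new stereocentre, is set by chirality transfer from C6: the acetyl group lies on the ring face opposite to O8, the chelate keeps both oxygens syn-periplanar, and C8 therefore bonds to the carbonyl face that leaves the C7 hydroxyl cis to O8 and the methyl group trans (7R), while C8 and C8a keep their configuration. The step needs migration of sp3 C8 in preference to vinylic C5, which is secured by the reversibility of the shift together with three features of the substrate: the silyloxy donor on C8 raises its migratory aptitude, only C8 migration leaves the new ketone conjugated, and only that isomer is removed irreversibly by pyran closure, since a hard oxophilic Lewis acid does not activate the unpolarised enyne of 12. Because the vinylogous ester carbonyl of 14 is a poor acceptor for the reverse shift, C7 should not equilibrate after ring closure.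

Step 9
Reactants: 14 (7R,8R,8aR)-8-(TBSO)-7-hydroxy-7-methyl-3-[(1E)-prop-1-en-1-yl]-1,7,8,8a-tetrahydro-6H-isochromen-6-one
Product: 15 (7R,8R,8aR)-7,8-dihydroxy-7-methyl-3-[(1E)-prop-1-en-1-yl]-1,7,8,8a-tetrahydro-6H-isochromen-6-one
Conditions: HF·pyridine, pyridine, THF, 0 °C to rt
Reagents that add atoms: none
Why: Fluoride-driven cleavage of the hindered secondary silyl ether under buffered, weakly acidic conditions spares the vinylogous ester, the tertiary α-ketol and the base-sensitive C8a centre.

Step 10
Reactants: 16 orsellinic acid (2,4-dihydroxy-6-methylbenzoic acid)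
Product: 18 2,4-bis(TBSO)-6-methylbenzoic acid, via tris-silyl orsellinate 17 (not isolated)
Conditions: TBSCl (3.5 equiv), imidazole, DMF, rt; then AcOH/THF/H2O, rt
Reagents that add atoms: tert-butyldimethylsilyl chloride, CC(C)(C)[Si](C)(C)Cl
Why: Exhaustive silylation followed by selective solvolysis of the far more labile silyl ester is the standard way to silyl-protected hydroxybenzoic acids.

Step 11
Reactants: 18 2,4-bis(TBSO)-6-methylbenzoic acid; 15 (7R,8R,8aR)-7,8-dihydroxy-7-methyl-3-[(1E)-prop-1-en-1-yl]-1,7,8,8a-tetrahydro-6H-isochromen-6-one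
Product: 20 (7R,8R,8aR)-7-hydroxy-7-methyl-6-oxo-3-[(1E)-prop-1-en-1-yl]-1,7,8,8a-tetrahydro-6H-isochromen-8-yl 2,4-bis(TBSO)-6-methylbenzoate, via acid chloride 19 (not isolated)
Conditions: 18, 1-chloro-N,N,2-trimethylprop-1-en-1-amine, CH2Cl2, 0 °C; then 15, pyridine, DMAP (cat.), CH2Cl2, 0 °C to rt
Reagents that add atoms: none
Why: DMAP-catalysed acylation with an acid chloride made under neutral conditions (α-chloroenamine) should take the secondary C8 hydroxyl in preference to the tertiary C7 hydroxyl on steric grounds, and the weak base pyridine avoids vinylogous E1cB loss of the new ester.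

Step 12
Reactants: 20 (7R,8R,8aR)-7-hydroxy-7-methyl-6-oxo-3-[(1E)-prop-1-en-1-yl]-1,7,8,8a-tetrahydro-6H-isochromen-8-yl 2,4-bis(TBSO)-6-methylbenzoate
Product: 21 berkazaphilone C
Conditions: Et3N·3HF, THF, rt
Reagents that add atoms: none
Why: Mild, nearly neutral fluoride desilylation of the two aryl silyl ethers avoids base, which could trigger elimination of the orsellinate or acyl migration to O7, and touches no stereocentre.

Compound list
1 | (E)-but-2-enal | C/C=C/C=O | starting material
2 | (3E)-1,1-dibromopenta-1,3-diene | C/C=C/C=C(Br)Br | intermediate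
3 | (4R)-4-(TBSO)cyclopent-2-en-1-one | O=C1C=C[C@H](O[Si](C)(C)C(C)(C)C)C1 | starting material
4 | lithium (3S)-3-(TBSO)cyclopenta-1,4-dien-1-olate (cross-conjugated enolate of 3, not isolated) | [Li]OC1=C[C@@H](O[Si](C)(C)C(C)(C)C)C=C1 | intermediate
5 | (4S,5R)-4-(TBSO)-5-(hydroxymethyl)cyclopent-2-en-1-one | O=C1C=C[C@H](O[Si](C)(C)C(C)(C)C)[C@H]1CO | intermediate
6 | (4S,5R)-4-(TBSO)-5-(TBSO-methyl)cyclopent-2-en-1-one | O=C1C=C[C@H](O[Si](C)(C)C(C)(C)C)[C@H]1CO[Si](C)(C)C(C)(C)C | intermediate
7 | lithium (3E)-pent-3-en-1-yn-1-ide (not isolated) | [Li]C#C/C=C/C | intermediate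
8 | (1S,4S,5R)-4-(TBSO)-5-(TBSO-methyl)-1-[(3E)-pent-3-en-1-yn-1-yl]cyclopent-2-en-1-ol | C/C=C/C#C[C@]1(O)C=C[C@H](O[Si](C)(C)C(C)(C)C)[C@H]1CO[Si](C)(C)C(C)(C)C | intermediate
9 | (4R,5R)-5-(TBSO)-4-(TBSO-methyl)-3-[(3E)-pent-3-en-1-yn-1-yl]cyclopent-2-en-1-one | C/C=C/C#CC1=CC(=O)[C@H](O[Si](C)(C)C(C)(C)C)[C@H]1CO[Si](C)(C)C(C)(C)C | intermediate
10 | (1S,4R,5R)-5-(TBSO)-4-(TBSO-methyl)-1-(1-ethoxyethenyl)-3-[(3E)-pent-3-en-1-yn-1-yl]cyclopent-2-en-1-ol | C/C=C/C#CC1=C[C@@](O)(C(=C)OCC)[C@H](O[Si](C)(C)C(C)(C)C)[C@H]1CO[Si](C)(C)C(C)(C)C | intermediate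
11 | 1-[(1S,4R,5R)-5-(TBSO)-4-(TBSO-methyl)-1-hydroxy-3-[(3E)-pent-3-en-1-yn-1-yl]cyclopent-2-en-1-yl]ethan-1-one (not isolated) | C/C=C/C#CC1=C[C@@](O)(C(C)=O)[C@H](O[Si](C)(C)C(C)(C)C)[C@H]1CO[Si](C)(C)C(C)(C)C | intermediate
12 | 1-[(1S,4R,5R)-5-(TBSO)-1-hydroxy-4-(hydroxymethyl)-3-[(3E)-pent-3-en-1-yn-1-yl]cyclopent-2-en-1-yl]ethan-1-one | C/C=C/C#CC1=C[C@@](O)(C(C)=O)[C@H](O[Si](C)(C)C(C)(C)C)[C@H]1CO | intermediate
13 | (4R,5R,6R)-5-(TBSO)-6-hydroxy-4-(hydroxymethyl)-6-methyl-3-[(3E)-pent-3-en-1-yn-1-yl]cyclohex-2-en-1-one (not isolated) | C/C=C/C#CC1=CC(=O)[C@](C)(O)[C@H](O[Si](C)(C)C(C)(C)C)[C@H]1CO | intermediate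
14 | (7R,8R,8aR)-8-(TBSO)-7-hydroxy-7-methyl-3-[(1E)-prop-1-en-1-yl]-1,7,8,8a-tetrahydro-6H-isochromen-6-one | C/C=C/C1=CC2=CC(=O)[C@](C)(O)[C@H](O[Si](C)(C)C(C)(C)C)[C@H]2CO1 | intermediate
15 | (7R,8R,8aR)-7,8-dihydroxy-7-methyl-3-[(1E)-prop-1-en-1-yl]-1,7,8,8a-tetrahydro-6H-isochromen-6-one | C/C=C/C1=CC2=CC(=O)[C@](C)(O)[C@H](O)[C@H]2CO1 | intermediate
16 | orsellinic acid | Cc1cc(O)cc(O)c1C(=O)O | starting material
17 | tert-butyldimethylsilyl 2,4-bis(TBSO)-6-methylbenzoate (not isolated) | Cc1cc(O[Si](C)(C)C(C)(C)C)cc(O[Si](C)(C)C(C)(C)C)c1C(=O)O[Si](C)(C)C(C)(C)C | intermediate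
18 | 2,4-bis(TBSO)-6-methylbenzoic acid | Cc1cc(O[Si](C)(C)C(C)(C)C)cc(O[Si](C)(C)C(C)(C)C)c1C(=O)O | intermediate
19 | 2,4-bis(TBSO)-6-methylbenzoyl chloride (not isolated) | Cc1cc(O[Si](C)(C)C(C)(C)C)cc(O[Si](C)(C)C(C)(C)C)c1C(=O)Cl | intermediate
20 | (7R,8R,8aR)-7-hydroxy-7-methyl-6-oxo-3-[(1E)-prop-1-en-1-yl]-1,7,8,8a-tetrahydro-6H-isochromen-8-yl 2,4-bis(TBSO)-6-methylbenzoate | C/C=C/C1=CC2=CC(=O)[C@](C)(O)[C@H](OC(=O)c3c(C)cc(O[Si](C)(C)C(C)(C)C)cc3O[Si](C)(C)C(C)(C)C)[C@H]2CO1 | intermediate
21 | berkazaphilone C, (7R,8R,8aR) | C/C=C/C1=CC2=CC(=O)[C@](C)(O)[C@H](OC(=O)c3c(C)cc(O)cc3O)[C@H]2CO1 | target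

Total step count: 12. Longest linear sequence: 10 steps (3 to 21 through steps 2 to 9, 11 and 12).

Steps most likely to fail

Step 8. Several processes could defeat the cascade:
- The shift may stall because the product binds the catalyst.
- The tertiary allylic alcohol may ionise.
- Migration of the vinylic carbon may dominate without returning.
- Loss of the C8 silyl group may open a retro-aldol cleavage.
- The hydroxyl may close in the 5-exo mode, or not close at all, under a hard Lewis acid.

The fallback separates the two events and runs each under its classical promoter. It sets out from 10. Brief hydrolysis with oxalic acid in wet THF stops at the bis-silyl ketol 11, which is now isolated. Al(OtBu)3 in toluene at 80 °C follows; this is the aluminium alkoxide α-ketol ring enlargement known from steroid D-homoannulation, it is again chelate controlled, and no free primary alcohol is present that could transfer hydride. It gives (4R,5R,6R)-5-(TBSO)-4-(TBSO-methyl)-6-hydroxy-6-methyl-3-[(3E)-pent-3-en-1-yn-1-yl]cyclohex-2-en-1-one F1. HF·pyridine buffered with pyridine frees only the primary alcohol and gives 13, now isolated. AgOTf (5 mol %) in CH2Cl2 closes the pyran by the known 6-endo-dig cycloisomerisation of alkynyl alcohols. The fallback returns to the route at 14.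

Step 2. Four processes may interfere: β-elimination of silanolate from the cross-conjugated enolate, proton exchange that leads to double hydroxymethylation, retro-aldol cleavage, and dehydration of the free β-hydroxy ketone on work-up. The fallback replaces the reversible aldol by an irreversible C-alkylation. It sets out from 3, whose kinetic enolate is quenched at −78 °C with 4-methoxybenzyl chloromethyl ether to give (4S,5R)-4-(TBSO)-5-{[(4-methoxybenzyl)oxy]methyl}cyclopent-2-en-1-one F2. This compound carries no aldol hydroxyl and can be purified. DDQ in wet CH2Cl2 releases the alcohol just before silylation, and the fallback returns to the route at 5.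

Step 11. Acylation may be slow because both partners are hindered. Acyl transfer to O7, loss of the ortho silyl group and base-induced elimination of the new ester may compete. The fallback builds the arene on the alcohol instead of coupling a finished acid. It sets out from 15.
- Commercial 2,2,6-trimethyl-4H-1,3-dioxin-4-one is C-acetylated through its lithium dienolate (LiN(iPr)2, then N-acetylimidazole) to 2,2-dimethyl-6-(2-oxopropyl)-4H-1,3-dioxin-4-one F3.
- The dianion of this compound is acetylated once more at the terminal carbon to 6-(2,4-dioxopentyl)-2,2-dimethyl-4H-1,3-dioxin-4-one F4.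
- Heating F4 and 15 in toluene at 110 °C releases an unhindered acylketene by retro-Diels–Alder cleavage. The secondary C8 hydroxyl traps it to give (7R,8R,8aR)-7-hydroxy-7-methyl-6-oxo-3-[(1E)-prop-1-en-1-yl]-1,7,8,8a-tetrahydro-6H-isochromen-8-yl 3,5,7-trioxooctanoate F5.
- Et3N in CH2Cl2 followed by dilute acid brings about the known biomimetic aldol aromatisation to the orsellinate.

The fallback returns to the route directly at 21, so that steps 10 and 12 are not needed.

Further compounds
F1 | step 8 | (4R,5R,6R)-5-(TBSO)-4-(TBSO-methyl)-6-hydroxy-6-methyl-3-[(3E)-pent-3-en-1-yn-1-yl]cyclohex-2-en-1-one | C/C=C/C#CC1=CC(=O)[C@](C)(O)[C@H](O[Si](C)(C)C(C)(C)C)[C@H]1CO[Si](C)(C)C(C)(C)C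
F2 | step 2 | (4S,5R)-4-(TBSO)-5-{[(4-methoxybenzyl)oxy]methyl}cyclopent-2-en-1-one | O=C1C=C[C@H](O[Si](C)(C)C(C)(C)C)[C@H]1COCc1ccc(OC)cc1
F3 | step 11 | 2,2-dimethyl-6-(2-oxopropyl)-4H-1,3-dioxin-4-one | CC(=O)CC1=CC(=O)OC(C)(C)O1
F4 | step 11 | 6-(2,4-dioxopentyl)-2,2-dimethyl-4H-1,3-dioxin-4-one | CC(=O)CC(=O)CC1=CC(=O)OC(C)(C)O1
F5 | step 11 | (7R,8R,8aR)-7-hydroxy-7-methyl-6-oxo-3-[(1E)-prop-1-en-1-yl]-1,7,8,8a-tetrahydro-6H-isochromen-8-yl 3,5,7-trioxooctanoate | C/C=C/C1=CC2=CC(=O)[C@](C)(O)[C@H](OC(=O)CC(=O)CC(=O)CC(C)=O)[C@H]2CO1
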